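**Retrosynthetic overview**
1. Locants: ring A = C1 (C–OH, C6H2OAc), C3 (dienyl), C5 (bond to ring B); ring B = C1' (on C5), C2' (C=O), C3'=C4', C5' (CH3). Target 30 ⇐ diol 29 (acetylation last) ⇐ bicyclic ketone 24 by C3'–C4' dehydrogenation and kinetic re-protonation at C1'.
2. Key step: acyclic keto-nitrile 21 ⇒ 24 in one SmI2 operation. Ring A closes first (ketyl–olefin 5-exo, C1–C5), then ring B (the alkylsamarium adds to the nitrile, C1'–C2').
3. 21 ⇐ Wittig of keto-aldehyde 16 with the ylide from phosphonium salt 19; C5' comes from (S)-1-bromo-3-chloro-2-methylpropane.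
4. 16 ⇐ Rh/(R)-BINAP 1,4-addition of the (Z)-dienylboron species from iodide 6 to enone 12 (sets C3); 12 ⇐ 4,4-diethoxybut-1-yne + TBSOCH2CHO.
5. 6 ⇐ but-2-yn-1-ol (Red-Al/I2 fixes the Z trisubstituted alkene), then allyl–alkenyl coupling.

Assumption: the SMILES is taken as drawn (2Z side-chain alkene; methyl and cyclopentyl cis on the cyclopentenone), and 5, 7, 8, 17 and the Schwartz reagent are treated as commercial (TBS = tert-butyldimethylsilyl).

**Route**

Step 1
Reactants: 1 but-2-yn-1-ol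
Product: 3 (Z)-3-iodobut-2-en-1-ol, via cyclic vinylalanate 2 (not isolated)
Conditions: Red-Al, THF, 0 °C → rt; EtOAc; then I2, −78 °C → rt
Reagents that add atoms: iodine (II)
Why: alkoxide-directed trans-hydroalumination of the propargylic alcohol puts Al on C3 cis to CH2O, and iodinolysis with retention gives the Z vinyl iodide, which fixes the side-chain alkene geometry.

Step 2
Reactants: 3 (Z)-3-iodobut-2-en-1-ol
Product: 4 (Z)-1-bromo-3-iodobut-2-ene
Conditions: CBr4, PPh3, CH2Cl2, 0 °C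
Reagents that add atoms: carbon tetrabromide (BrC(Br)(Br)Br)
Why: Appel bromination of the primary allylic alcohol is an SN2 at CH2 that leaves the vinyl iodide and the alkene geometry untouched.

Step 3
Reactants: 4 (Z)-1-bromo-3-iodobut-2-ene; 5 2-methylprop-1-enylmagnesium bromide
Product: 6 (Z)-2-iodo-6-methylhepta-2,5-diene
Conditions: CuI (10 mol %), THF, −30 → 0 °C
Reagents that add atoms: none
Why: Cu-catalysed SN2 allyl–alkenyl Grignard coupling, in which SN2' is blocked by the fully substituted γ-carbon and the vinyl iodide is inert at this temperature.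

Step 4
Reactants: 7 4,4-diethoxybut-1-yne; 8 (tert-butyldimethylsilyloxy)acetaldehyde
Product: 11 (E)-1-(TBS-oxy)-6,6-diethoxyhex-3-en-2-ol (racemic), via alkenylzirconocene chloride 9 (not isolated), via alkenyl(methyl)zinc 10 (not isolated)
Conditions: Cp2Zr(H)Cl, CH2Cl2, rt; Me2Zn, toluene, −65 °C; then 8, 0 °C
Reagents that add atoms: none
Why: syn-hydrozirconation of the terminal alkyne gives the E alkenyl metal and Zr→Zn transmetalation allows clean 1,2-addition to the aldehyde (Wipf protocol); the carbinol centre is racemic and is oxidised away in step 5.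

Step 5
Reactants: 11 (E)-1-(TBS-oxy)-6,6-diethoxyhex-3-en-2-ol
Product: 12 (E)-1-(TBS-oxy)-6,6-diethoxyhex-3-en-2-one
Conditions: MnO2, CH2Cl2, rt
Reagents that add atoms: none
Why: chemoselective MnO2 oxidation of the allylic alcohol to the E enone, with acetal and silyl ether inert.

Step 6
Reactants: 6 (Z)-2-iodo-6-methylhepta-2,5-diene; 12 (E)-1-(TBS-oxy)-6,6-diethoxyhex-3-en-2-one
Product: 15 (4S,5Z)-1-(TBS-oxy)-4-(2,2-diethoxyethyl)-5,9-dimethyldeca-5,8-dien-2-one, via alkenyllithium 13 (not isolated), via lithium alkenylborate 14 (not isolated)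
Conditions: t-BuLi (2 equiv), Et2O, −78 °C; B(OMe)3, −78 °C → rt; then 12, [Rh(OH)((R)-binap)]2 (3 mol % Rh), dioxane/H2O 10:1, 40 °C
Reagents that add atoms: none
Why: Hayashi–Miyaura Rh-catalysed asymmetric 1,4-addition, in which I/Li exchange and B/Rh transmetalation retain the Z alkenyl geometry and (R)-BINAP delivers the alkenyl group to the α-Re face of the E enone (mirror image of the (S)-BINAP/α-Si rule) to set C3 as S.

Step 7
Reactants: 15 (4S,5Z)-1-(TBS-oxy)-4-(2,2-diethoxyethyl)-5,9-dimethyldeca-5,8-dien-2-one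
Product: 16 (3S,4Z)-3-[3-(TBS-oxy)-2-oxopropyl]-4,8-dimethylnona-4,7-dienal
Conditions: AcOH/THF/H2O (4:2:1), rt
Reagents that add atoms: water (O)
Why: mild acid hydrolysis of the acyclic diethyl acetal, which spares the primary TBS ether and the C3 centre (not α to a carbonyl).

Step 8
Reactants: 17 (S)-1-bromo-3-chloro-2-methylpropane
Product: 18 (R)-5-chloro-4-methylpentanenitrile
Conditions: MeCN, n-BuLi, THF, −78 °C; then 17, −78 → 0 °C
Reagents that add atoms: acetonitrile (CC#N)
Why: SN2 alkylation of lithioacetonitrile at the primary bromide (Br far more reactive than Cl); the stereocentre is not involved and keeps its configuration (S → R is a CIP change only).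

Step 9
Reactants: 18 (R)-5-chloro-4-methylpentanenitrile
Product: 19 (R)-(4-cyano-2-methylbutyl)triphenylphosphonium iodide
Conditions: NaI, PPh3, MeCN, reflux
Reagents that add atoms: triphenylphosphine (c1ccc(cc1)P(c1ccccc1)c1ccccc1); sodium iodide ([Na+].[I-])
Why: in situ Finkelstein exchange followed by SN2 quaternisation of PPh3 at the primary carbon, with the stereocentre untouched.

Step 10
Reactants: 19 (R)-(4-cyano-2-methylbutyl)triphenylphosphonium iodide; 16 (3S,4Z)-3-[3-(TBS-oxy)-2-oxopropyl]-4,8-dimethylnona-4,7-dienal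
Product: 21 (4R,5Z,8S,9Z)-8-[3-(TBS-oxy)-2-oxopropyl]-4,9,13-trimethyltetradeca-5,9,12-trienenitrile, via phosphorus ylide 20 (not isolated)
Conditions: NaHMDS, THF, −78 °C; then 16, −78 → 0 °C
Reagents that add atoms: none
Why: Wittig olefination with a non-stabilised ylide takes the aldehyde over the hindered ketone at −78 °C; the (mainly Z) geometry of the new alkene is irrelevant because both of its carbons become sp3 in step 11, and no stereocentre is touched.

Step 11
Reactants: 21 (4R,5Z,8S,9Z)-8-[3-(TBS-oxy)-2-oxopropyl]-4,9,13-trimethyltetradeca-5,9,12-trienenitrile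
Product: 24 (2R,3R)-2-[(1S,2R,4S)-2-hydroxy-2-(TBS-oxymethyl)-4-[(2Z)-6-methylhepta-2,5-dien-2-yl]cyclopentyl]-3-methylcyclopentan-1-one, via alkylsamarium 22 (not isolated), via ketimine 23 (not isolated)
Conditions: SmI2 (2.5 equiv), HMPA (10 equiv), THF, 0 °C → rt (21 added slowly); then 1 M aq. HCl, 0 °C
Reagents that add atoms: water (O)
Why: Proposed new method: SmI2/HMPA reduces the ketone to a ketyl that closes ring A by 5-exo attack on the unactivated alkene through a chair transition state with the C3 dienyl group pseudo-equatorial (new C5 substituent cis to it) and the bulky O–Sm anti to the alkene (tertiary OH trans to the C5–C1' bond); the secondary radical is reduced to alkylsamarium 22, which adds 5-exo to the Sm(III)-bound nitrile to close ring B as metallo-ketimine 23, inert to further reduction and hydrolysed to the ketone on work-up; the closest known chemistry is Molander's sequential ketyl–olefin cyclisation/organosamarium trapping and SmI2 Barbier-type additions to nitriles, and C1' (formed mainly trans to the methyl) is corrected in step 13.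

Step 12
Reactants: 24 (2R,3R)-2-[(1S,2R,4S)-2-hydroxy-2-(TBS-oxymethyl)-4-[(2Z)-6-methylhepta-2,5-dien-2-yl]cyclopentyl]-3-methylcyclopentan-1-one
Product: 26 (4R,5R)-5-[(1S,2R,4S)-2-hydroxy-2-(TBS-oxymethyl)-4-[(2Z)-6-methylhepta-2,5-dien-2-yl]cyclopentyl]-4-methylcyclopent-2-en-1-one, via lithium enolate 25 (not isolated)
Conditions: LDA (2.2 equiv), THF, −78 °C; then PhS(Cl)=N-t-Bu (1.5 equiv), −78 °C
Reagents that add atoms: none
Why: Mukaiyama dehydrogenation, in which LDA forms the alkoxide and the kinetic enolate at the unhindered C3' methylene, S-sulfinimidoylation and syn-elimination then give the C3'=C4' enone without touching C1' or C5'.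

Step 13
Reactants: 26 (4R,5R)-5-[(1S,2R,4S)-2-hydroxy-2-(TBS-oxymethyl)-4-[(2Z)-6-methylhepta-2,5-dien-2-yl]cyclopentyl]-4-methylcyclopent-2-en-1-one
Product: 29 (4R,5S)-5-[(1S,2R,4S)-2-hydroxy-2-(hydroxymethyl)-4-[(2Z)-6-methylhepta-2,5-dien-2-yl]cyclopentyl]-4-methylcyclopent-2-en-1-one, via lithium dienolate 27 (not isolated), via cis-enone silyl ether 28 (not isolated)
Conditions: LDA (2.5 equiv), THF, −78 °C; 2,6-di-tert-butylphenol (5 equiv), −78 °C; then HF·pyridine, pyridine, −78 → 0 °C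
Reagents that add atoms: none
Why: α'-deprotonation gives the cross-conjugated dienolate (C1' becomes planar) and kinetic protonation by the hindered phenol on the ring-B face anti to the adjacent C5' methyl places the cyclopentyl group cis to that methyl (contra-thermodynamic, as in epi-jasmonate chemistry; recovered trans isomer can be recycled through the same enolate), after which HF·pyridine removes the primary TBS ether without base.

Step 14
Reactants: 29 (4R,5S)-5-[(1S,2R,4S)-2-hydroxy-2-(hydroxymethyl)-4-[(2Z)-6-methylhepta-2,5-dien-2-yl]cyclopentyl]-4-methylcyclopent-2-en-1-one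
Product: 30 [(1R,2S,4S)-1-hydroxy-2-[(1S,5R)-5-methyl-2-oxocyclopent-3-en-1-yl]-4-[(2Z)-6-methylhepta-2,5-dien-2-yl]cyclopentyl]methyl acetate
Conditions: Ac2O (1.2 equiv), pyridine, CH2Cl2, 0 °C
Reagents that add atoms: acetic anhydride (CC(=O)OC(C)=O)
Why: selective O-acetylation of the primary alcohol (the tertiary carbinol does not react), run without DMAP so that the epimerisable cis C1' centre is preserved.

**Compound list**
1 | but-2-yn-1-ol | CC#CCO | starting material
2 | sodium cyclic alkenylalanate (Al on C3, cis to CH2O) | [Na+].CC1=CCO[Al-]1(OCCOC)OCCOC | intermediate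
3 | (Z)-3-iodobut-2-en-1-ol | I/C(C)=C\CO | intermediate
4 | (Z)-1-bromo-3-iodobut-2-ene | I/C(C)=C\CBr | intermediate
5 | 2-methylprop-1-enylmagnesium bromide | CC(C)=C[Mg]Br | starting material
6 | (Z)-2-iodo-6-methylhepta-2,5-diene | I/C(C)=C\CC=C(C)C | intermediate
7 | 4,4-diethoxybut-1-yne | C#CCC(OCC)OCC | starting material
8 | (tert-butyldimethylsilyloxy)acetaldehyde | CC(C)(C)[Si](C)(C)OCC=O | starting material
9 | chloro[(1E)-4,4-diethoxybut-1-enyl]zirconocene | CCOC(C/C=C/[Zr](Cl)(C1C=CC=C1)C1C=CC=C1)OCC | intermediate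
10 | [(1E)-4,4-diethoxybut-1-enyl](methyl)zinc | CCOC(C/C=C/[Zn]C)OCC | intermediate
11 | (E)-1-(TBS-oxy)-6,6-diethoxyhex-3-en-2-ol (racemic) | CCOC(C/C=C/C(O)CO[Si](C)(C)C(C)(C)C)OCC | intermediate
12 | (E)-1-(TBS-oxy)-6,6-diethoxyhex-3-en-2-one | CCOC(C/C=C/C(=O)CO[Si](C)(C)C(C)(C)C)OCC | intermediate
13 | (E)-(6-methylhepta-2,5-dien-2-yl)lithium | [Li]/C(C)=C\CC=C(C)C | intermediate
14 | lithium trimethoxy[(2E)-6-methylhepta-2,5-dien-2-yl]borate | [Li+].CO[B-](OC)(OC)/C(C)=C\CC=C(C)C | intermediate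
15 | (4S,5Z)-1-(TBS-oxy)-4-(2,2-diethoxyethyl)-5,9-dimethyldeca-5,8-dien-2-one | CC(C)(C)[Si](C)(C)OCC(=O)C[C@@H](/C(C)=C\CC=C(C)C)CC(OCC)OCC | intermediate
16 | (3S,4Z)-3-[3-(TBS-oxy)-2-oxopropyl]-4,8-dimethylnona-4,7-dienal | CC(C)(C)[Si](C)(C)OCC(=O)C[C@@H](/C(C)=C\CC=C(C)C)CC=O | intermediate
17 | (S)-1-bromo-3-chloro-2-methylpropane | ClC[C@H](C)CBr | starting material
18 | (R)-5-chloro-4-methylpentanenitrile | ClC[C@H](C)CCC#N | intermediate
19 | (R)-(4-cyano-2-methylbutyl)triphenylphosphonium iodide | c1ccccc1[P+](c1ccccc1)(c1ccccc1)C[C@H](C)CCC#N.[I-] | intermediate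
20 | (R)-(4-cyano-2-methylbutylidene)triphenylphosphorane | c1ccccc1P(c1ccccc1)(c1ccccc1)=C[C@H](C)CCC#N | intermediate
21 | (4R,5Z,8S,9Z)-8-[3-(TBS-oxy)-2-oxopropyl]-4,9,13-trimethyltetradeca-5,9,12-trienenitrile | CC(C)(C)[Si](C)(C)OCC(=O)C[C@@H](/C(C)=C\CC=C(C)C)C/C=C\[C@H](C)CCC#N | intermediate
22 | ring-A alkylsamarium (C1–O–SmI2 alkoxide, SmI2 on C1') | CC(C)(C)[Si](C)(C)OC[C@@]1(O[Sm](I)I)C[C@@H](/C(C)=C\CC=C(C)C)C[C@H]1C([Sm](I)I)[C@H](C)CCC#N | intermediate
23 | bicyclic N–H ketimine (C1' epimers) | CC(C)(C)[Si](C)(C)OC[C@@]1(O)C[C@@H](/C(C)=C\CC=C(C)C)C[C@H]1C1C(=N)CC[C@H]1C | intermediate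
24 | (2R,3R)-2-[(1S,2R,4S)-2-hydroxy-2-(TBS-oxymethyl)-4-[(2Z)-6-methylhepta-2,5-dien-2-yl]cyclopentyl]-3-methylcyclopentan-1-one | CC(C)(C)[Si](C)(C)OC[C@@]1(O)C[C@@H](/C(C)=C\CC=C(C)C)C[C@H]1[C@@H]1C(=O)CC[C@H]1C | intermediate
25 | dilithium alkoxide/C2'=C3' enolate of 24 | CC(C)(C)[Si](C)(C)OC[C@@]1(O[Li])C[C@@H](/C(C)=C\CC=C(C)C)C[C@H]1[C@@H]1C(O[Li])=CC[C@H]1C | intermediate
26 | (4R,5R)-5-[(1S,2R,4S)-2-hydroxy-2-(TBS-oxymethyl)-4-[(2Z)-6-methylhepta-2,5-dien-2-yl]cyclopentyl]-4-methylcyclopent-2-en-1-one (trans) | CC(C)(C)[Si](C)(C)OC[C@@]1(O)C[C@@H](/C(C)=C\CC=C(C)C)C[C@H]1[C@@H]1C(=O)C=C[C@H]1C | intermediate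
27 | dilithium alkoxide/cross-conjugated dienolate of 26 | CC(C)(C)[Si](C)(C)OC[C@@]1(O[Li])C[C@@H](/C(C)=C\CC=C(C)C)C[C@H]1C1=C(O[Li])C=C[C@H]1C | intermediate
28 | (4R,5S)-5-[(1S,2R,4S)-2-hydroxy-2-(TBS-oxymethyl)-4-[(2Z)-6-methylhepta-2,5-dien-2-yl]cyclopentyl]-4-methylcyclopent-2-en-1-one (cis) | CC(C)(C)[Si](C)(C)OC[C@@]1(O)C[C@@H](/C(C)=C\CC=C(C)C)C[C@H]1[C@H]1C(=O)C=C[C@H]1C | intermediate
29 | (4R,5S)-5-[(1S,2R,4S)-2-hydroxy-2-(hydroxymethyl)-4-[(2Z)-6-methylhepta-2,5-dien-2-yl]cyclopentyl]-4-methylcyclopent-2-en-1-one | OC[C@@]1(O)C[C@@H](/C(C)=C\CC=C(C)C)C[C@H]1[C@H]1C(=O)C=C[C@H]1C | intermediate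
30 | [(1R,2S,4S)-1-hydroxy-2-[(1S,5R)-5-methyl-2-oxocyclopent-3-en-1-yl]-4-[(2Z)-6-methylhepta-2,5-dien-2-yl]cyclopentyl]methyl acetate | CC(=O)OC[C@@]1(O)C[C@@H](/C(C)=C\CC=C(C)C)C[C@H]1[C@H]1C(=O)C=C[C@H]1C | target

**Step count**
Total: 14 steps. Longest linear sequence: 10 steps (1, 2, 3, 6, 7, 10, 11, 12, 13, 14).

**Three steps most likely to fail**

Step 11 (SmI2 bis-cyclisation). The risks are C–O cleavage of the α-silyloxy ketyl before it reaches the unactivated alkene, and loss of the secondary radical or alkylsamarium (H-abstraction from THF, α-deprotonation of the nitrile) before ring B closes. The fallback sets out from 16 and buys ring B instead of making it in the cascade. Cu(OTf)2/Feringa phosphoramidite-catalysed addition of Me2Zn to cyclopent-2-enone (ligand enantiomer giving the 3R adduct) is followed by trapping of the zinc enolate at the aldehyde of 16, which gives the aldol adduct F1. MsCl/Et3N then DBU gives the (E)-alkylidenecyclopentanone F2. SmI2 (2.2 equiv) with t-BuOH in THF at −78 °C then closes ring A onto the now activated exocyclic enone, fast enough to outrun C–O cleavage and under the same chair/anti control; protonation of the samarium enolate returns the route at 24 (either C1' epimer, both converge in step 13).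

Step 13 (kinetic protonation at C1'). The risks are competing γ-deprotonation at C5'–H, which would scramble the methyl centre, and weak facial selectivity. The fallback sets out from 24 and moves the epimerisation one oxidation level earlier, where no α'/γ competition exists. Thermodynamic silylation (TMSCl, NaI, Et3N, MeCN) gives the tetrasubstituted silyl enol ether F3 (tertiary OH also silylated). MeLi in THF at 0 °C regenerates the enolate, and 2,6-di-tert-butylphenol at −78 °C with citric acid work-up gives the cis-ketone F4. LDA/PhS(Cl)=N-t-Bu as in step 12 (kinetic C3' enolate, C1' untouched) then returns the route at 28, which is desilylated to 29 as in step 13.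

Step 6 (Rh-catalysed alkenyl addition). The risks are slow transmetalation or protodeboronation of the α-branched Z-alkenylboron species, and low ee or the opposite facial sense with the acyclic enone. The fallback sets out from 6 and sets C3 by auxiliary control. Alkenyllithium 13 is converted with MgBr2·OEt2 and CuBr·SMe2 into the alkenylcopper reagent and added (THF/Me2S, −40 °C) to 4-benzyl-3-[(E)-5,5-diethoxypent-2-enoyl]oxazolidin-2-one (one enantiomer, chosen to deliver the same S centre at C3), giving the imide F5 (attack anti to benzyl in the chelated syn-s-cis conformer). Me3Al/MeNHOMe·HCl gives the Weinreb amide F6, MeMgBr the methyl ketone F7, and LDA (−78 °C, kinetic methyl enolate) followed by Davis oxaziridine the 1-hydroxy ketone F8. TBSCl/imidazole returns the route at 15.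

**Further compounds**
F1 | step 11 | (2R,3R)-2-[(3S,4Z)-1-hydroxy-3-[3-(TBS-oxy)-2-oxopropyl]-4,8-dimethylnona-4,7-dienyl]-3-methylcyclopentan-1-one (carbinol epimers) | CC(C)(C)[Si](C)(C)OCC(=O)C[C@@H](/C(C)=C\CC=C(C)C)CC(O)[C@@H]1C(=O)CC[C@H]1C
F2 | step 11 | (2E,3R)-2-[(3S,4Z)-3-[3-(TBS-oxy)-2-oxopropyl]-4,8-dimethylnona-4,7-dienylidene]-3-methylcyclopentan-1-one | CC(C)(C)[Si](C)(C)OCC(=O)C[C@@H](/C(C)=C\CC=C(C)C)C/C=C1/C(=O)CC[C@H]1C
F3 | step 13 | C1'=C2' trimethylsilyl enol ether of 24 with the tertiary OH as TMS ether | CC(C)(C)[Si](C)(C)OC[C@@]1(O[Si](C)(C)C)C[C@@H](/C(C)=C\CC=C(C)C)C[C@H]1C1=C(O[Si](C)(C)C)CC[C@H]1C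
F4 | step 13 | (2S,3R)-2-[(1S,2R,4S)-2-hydroxy-2-(TBS-oxymethyl)-4-[(2Z)-6-methylhepta-2,5-dien-2-yl]cyclopentyl]-3-methylcyclopentan-1-one (cis) | CC(C)(C)[Si](C)(C)OC[C@@]1(O)C[C@@H](/C(C)=C\CC=C(C)C)C[C@H]1[C@H]1C(=O)CC[C@H]1C
F5 | step 6 | 4-benzyl-3-[(3S,4Z)-3-(2,2-diethoxyethyl)-4,8-dimethylnona-4,7-dienoyl]oxazolidin-2-one (auxiliary stereochemistry not shown) | O=C1OCC(Cc2ccccc2)N1C(=O)C[C@@H](/C(C)=C\CC=C(C)C)CC(OCC)OCC
F6 | step 6 | (3S,4Z)-3-(2,2-diethoxyethyl)-N-methoxy-N,4,8-trimethylnona-4,7-dienamide | CON(C)C(=O)C[C@@H](/C(C)=C\CC=C(C)C)CC(OCC)OCC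
F7 | step 6 | (4S,5Z)-4-(2,2-diethoxyethyl)-5,9-dimethyldeca-5,8-dien-2-one | CC(=O)C[C@@H](/C(C)=C\CC=C(C)C)CC(OCC)OCC
F8 | step 6 | (4S,5Z)-4-(2,2-diethoxyethyl)-1-hydroxy-5,9-dimethyldeca-5,8-dien-2-one | OCC(=O)C[C@@H](/C(C)=C\CC=C(C)C)CC(OCC)OCC
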